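**Plan**

- Germacrane numbering is used: C3 carbinol, C4(Me)=C5, C6 OAc, C7 iPr, C8 OBz, C10(Me)=C1. The retrosynthesis first takes back the C3–H bond (ketone reduction), the C8 benzoate, and the C6 acetate together with the C8–H bond (Tishchenko transfer), which leads to 6‑hydroxy‑3,8‑diketone 20.
- Enabling feature: C3 and C8 are both oxygenated and lie 1,6 across the ten‑membered ring. Rejoining them gives cis‑glycol 18, two fused cyclohexenes: ring A (C3–C4–C5–C6–C7–C8) and ring B (C3–C2–C1–C10–C9–C8), each holding one alkene cis.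
- Ring B is then cut at C1=C10 (metathesis), C2–C3 (allyl Grignard) and C8–C9 (enolate methallylation). Ring A with its C4 methyl and C7 isopropyl is (S)‑carvone, to which the C6 and C8 oxygens are added.
- Forward order of rings: ring A is bought, ring B is closed by metathesis, and the ten‑membered ring appears last when the A/B fusion bond is cleaved with Pb(OAc)4.
- Stereochemistry: C7 comes from (S)‑carvone. C6 is set by γ‑hydroxylation anti to isopropyl followed by Mitsunobu inversion. C8 is set by Evans–Tishchenko hydride relay from C6–O (1,3‑anti). C3 is set by oxazaborolidine reagent control. Both alkenes are Z because each was held in a six‑membered ring. The C3 and C8 centres of the bicyclic intermediates are erased.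

Key step: step 13

Remark: ring carbons carry the germacrane numbers C1–C10 of the target in every intermediate, and α means the face of ring A that bears the C7 isopropyl group (β the opposite face).
Remark: 20 is written as the open hydroxy diketone; it may rest as the C6–O–C3 hemiketal, a ring–chain tautomer that is assumed to open readily under Lewis‑acid catalysis.

**Route**

Step 1
Reactants: 1 (S)-(+)-carvone
Product: 2 (S)-carvotanacetone [(5S)-5-isopropyl-2-methylcyclohex-2-en-1-one]
Conditions: H2 (1 atm), RhCl(PPh3)3 (cat.), benzene, rt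
Reagents that add atoms: none
Why: Homogeneous hydrogenation with RhCl(PPh3)3 reduces the unhindered 1,1‑disubstituted isopropenyl alkene far faster than the trisubstituted conjugated one and does not touch C7.

Step 2
Reactants: 2 (S)-carvotanacetone
Product: 3 (5S)-5-isopropyl-2-methylcyclohexa-1,3-dien-1-yl acetate
Conditions: isopropenyl acetate (neat), TsOH·H2O (cat.), reflux with removal of acetone
Reagents that add atoms: isopropenyl acetate, CC(=C)OC(C)=O
Why: Acid‑catalysed enol acetylation under equilibrating conditions should give the linear, fully conjugated dienyl acetate by loss of the γ‑hydrogen at C6.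

Step 3
Reactants: 3 (5S)-5-isopropyl-2-methylcyclohexa-1,3-dien-1-yl acetate
Product: 5 (4S,5S)-4-hydroxy-5-isopropyl-2-methylcyclohex-2-en-1-one, via 3,4-epoxy enol acetate 4 (not isolated)
Conditions: mCPBA, CH2Cl2, 0 °C; aq. NaHCO3 wash; then K2CO3 (cat.), MeOH, 0 °C
Reagents that add atoms: 3-chloroperoxybenzoic acid (mCPBA), OOC(=O)c1cccc(Cl)c1
Why: This is the classical γ‑hydroxylation of an enone through its dienol ester, in which the peracid epoxidises the remote C5=C6 bond (the enol‑acetate bond being deactivated by the acyloxy group) on the face opposite the C7 isopropyl group, and methanolysis of the enol acetate then opens the epoxide by E1cB elimination, so C6–OH is expected trans to isopropyl.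

Step 4
Reactants: 5 (4S,5S)-4-hydroxy-5-isopropyl-2-methylcyclohex-2-en-1-one
Product: 6 (1R,6S)-6-isopropyl-3-methyl-4-oxocyclohex-2-en-1-yl 4-nitrobenzoate
Conditions: 4-O2NC6H4CO2H, PPh3, iPrO2CN=NCO2iPr, THF, 0 °C to rt
Reagents that add atoms: 4-nitrobenzoic acid, O=C(O)c1ccc(cc1)[N+](=O)[O-]
Why: Mitsunobu esterification inverts C6 by SN2 displacement of the alkoxyphosphonium ion, as in the inversion of menthol‑type alcohols next to an isopropyl‑bearing carbon, and because C7–H is syn to the leaving group the anti elimination towards an aromatisable dienone is not available.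

Step 5
Reactants: 6 (1R,6S)-6-isopropyl-3-methyl-4-oxocyclohex-2-en-1-yl 4-nitrobenzoate
Product: 7 (4R,5S)-4-hydroxy-5-isopropyl-2-methylcyclohex-2-en-1-one
Conditions: K2CO3 (cat.), MeOH, 0 °C
Reagents that add atoms: none
Why: Carbonate‑catalysed transesterification removes the activated 4‑nitrobenzoate under conditions too mild to enolise the enone at C6.

Step 6
Reactants: 7 (4R,5S)-4-hydroxy-5-isopropyl-2-methylcyclohex-2-en-1-one
Product: 8 (4R,5S)-4-(tert-butyldimethylsilyloxy)-5-isopropyl-2-methylcyclohex-2-en-1-one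
Conditions: TBSCl, imidazole, DMF, rt
Reagents that add atoms: tert-butyldimethylsilyl chloride, CC(C)(C)[Si](C)(C)Cl
Why: Standard silylation of a secondary allylic alcohol (silyl chloride with imidazole) protects C6–O for the enolate and Grignard steps.

Step 7
Reactants: 8 (4R,5S)-4-(tert-butyldimethylsilyloxy)-5-isopropyl-2-methylcyclohex-2-en-1-one
Product: 10 6α-OTBS-8β-hydroxy enone, via sodium enolate 9 (not isolated)
Conditions: NaN(SiMe3)2, THF, −78 °C; then 2-(phenylsulfonyl)-3-phenyloxaziridine, −78 °C; aq. NH4Cl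
Reagents that add atoms: 2-(phenylsulfonyl)-3-phenyloxaziridine, O=S(=O)(c1ccccc1)N1OC1c1ccccc1
Why: Kinetic deprotonation gives the cross‑conjugated α′‑enolate 9, and its oxidation by the N‑sulfonyloxaziridine (enolate hydroxylation) installs the C8 oxygen, expected anti to isopropyl although this centre is re‑made in step 9.

Step 8
Reactants: 10 6α-OTBS-8β-hydroxy enone
Product: 11 6α-OTBS-8β-[(triisopropylsilyloxy)methoxy] enone
Conditions: iPr3SiOCH2Cl, iPr2NEt, Bu4NI (cat.), CH2Cl2, 0 °C to rt
Reagents that add atoms: (triisopropylsilyloxy)methyl chloride (TOMCl), CC(C)[Si](OCCl)(C(C)C)C(C)C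
Why: Alkoxymethyl ether formation with a chloromethyl ether and a hindered amine gives a base‑stable, fluoride‑labile group that cannot shift to the enolate oxygen in step 9 as a silyl ether could.

Step 9
Reactants: 11 6α-OTBS-8β-[(triisopropylsilyloxy)methoxy] enone, 12 methallyl bromide
Product: 14 6α-OTBS-8α-OTOM-8β-methallyl enone, via lithium enolate 13 (not isolated)
Conditions: LiN(iPr)2, THF, −78 °C; then 12, DMPU, −78 to −30 °C
Reagents that add atoms: none
Why: Enolate C‑alkylation of the tetrasubstituted α‑alkoxy enolate 13 with the reactive allylic bromide should occur on the face opposite the adjacent C7 isopropyl group, as in the 6,6‑dialkylation of carvone derivatives, so methallyl ends β and the C8 oxygen α.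

Step 10
Reactants: 14 6α-OTBS-8α-OTOM-8β-methallyl enone, 15 allylmagnesium bromide
Product: 16 3β-allyl-3α-hydroxy-8β-methallyl diene (6α-OTBS, 8α-OTOM)
Conditions: THF, −78 °C; aq. NH4Cl
Reagents that add atoms: none
Why: Substrate‑controlled 1,2‑addition of the allyl Grignard reagent should come from the β face, because the α face carries C8–OTOM, the C7 isopropyl and C6–OTBS, which places allyl cis to methallyl and C3–OH cis to C8–O at a centre that step 13 erases.

Step 11
Reactants: 16 3β-allyl-3α-hydroxy-8β-methallyl diene (6α-OTBS, 8α-OTOM)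
Product: 17 cis-fused 2-(TBSO)-1-isopropyl-4,7-dimethyl-8a-OTOM-1,2,4a,5,8,8a-hexahydronaphthalen-4a-ol (1-iPr, 2-O, 4a-OH and 8a-O all α)
Conditions: second-generation Grubbs catalyst RuCl2(=CHPh)(PCy3)(H2IMes) (5 mol %), CH2Cl2, 40 °C
Reagents that add atoms: none
Why: Ring‑closing metathesis of the cis‑disposed allyl and methallyl arms closes ring B as a trisubstituted cyclohexene with loss of ethylene, while the trisubstituted ring A alkene is inert.

Step 12
Reactants: 17 cis-fused bicyclic bis-ether
Product: 18 cis-fused 1-isopropyl-4,7-dimethyl-1,2,4a,5,8,8a-hexahydronaphthalene-2,4a,8a-triol (3α,6α,8α-triol in germacrane numbering)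
Conditions: Bu4NF, THF, rt
Reagents that add atoms: none
Why: Fluoride desilylation cleaves both Si–O bonds, and the C8 hemiformal anion released from the TOM group loses formaldehyde, which frees the cis‑glycol and the C6 hydroxyl in one operation.

Step 13
Reactants: 18 cis-fused triol
Product: 20 (1(10)Z,4Z,6S,7S)-6-hydroxy-7-isopropyl-4,10-dimethylcyclodeca-1(10),4-diene-3,8-dione, via cyclic tetravalent-lead diester 19 (not isolated)
Conditions: Pb(OAc)4, CH2Cl2, −20 °C, short contact; filtration through silica, used at once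
Reagents that add atoms: none
Why: The two tertiary ring‑fusion hydroxyls (C3–OH and C8–OH, both α and therefore cis) each displace an acetate from Pb(OAc)4 to give the five‑membered cyclic diester of tetravalent lead 19, which collapses in a concerted two‑electron fragmentation in which the C3–C8 bond breaks, both C–O bonds become C=O and lead leaves as divalent Pb(OAc)2. This is the Criegee glycol cleavage, and its closest precedent is the opening of cis‑decalin‑4a,8a‑diols to cyclodecane‑1,6‑diones. No ring is closed by bond formation: the ten‑membered ring appears when the bond shared by rings A and B is cut, a ring expansion by fragmentation that needs no high dilution. No stereocentre is created (C3 and C8 become trigonal, C6 and C7 are untouched), and both alkenes must emerge Z because each was held cis in a six‑membered ring. The step needs chemoselectivity for the glycol over the secondary allylic C6–OH and the two trisubstituted alkenes, which the cis‑diol geometry secures by making cyclic ester formation fast at −20 °C. It also needs the β‑hydroxy ketone and the skipped enone of 20 to survive, which the non‑basic, non‑nucleophilic medium and immediate use in step 14 should ensure.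

Step 14
Reactants: 20 6-hydroxy-3,8-diketone
Product: 22 (1(10)Z,4Z,6S,7R,8S)-6-acetoxy-8-hydroxy-7-isopropyl-4,10-dimethylcyclodeca-1(10),4-dien-3-one, via acetaldehyde hemiacetal 21 (not isolated)
Conditions: MeCHO (10 equiv), SmI2 (30 mol %, added to the aldehyde before 20), THF, −10 °C
Reagents that add atoms: acetaldehyde, CC=O
Why: In this Evans–Tishchenko reduction the C6 hydroxyl adds to acetaldehyde and hemiacetal 21, held on trivalent samarium together with the C8 carbonyl, delivers hydride through a six‑membered chair, which sets C8–OH anti to C6–O and leaves C6 as its acetate, while pre‑oxidising SmI2 with the aldehyde keeps divalent samarium away from the diketone.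

Step 15
Reactants: 22 6-acetoxy-8-hydroxy enone
Product: 23 (1(10)Z,4Z,6S,7R,8S)-6-acetoxy-8-benzoyloxy-7-isopropyl-4,10-dimethylcyclodeca-1(10),4-dien-3-one
Conditions: BzCl, pyridine, DMAP (cat.), CH2Cl2, 0 °C
Reagents that add atoms: benzoyl chloride, O=C(Cl)c1ccccc1
Why: Acylation of the only free hydroxyl with an acyl chloride under weakly basic, nucleophile‑catalysed conditions should not enolise the skipped enone.

Step 16
Reactants: 23 6-acetoxy-8-benzoyloxy enone
Product: 24 (1(10)Z,4Z,3R,6S,7R,8S)-6-acetoxy-8-benzoyloxy-3-hydroxy-7-isopropyl-4,10-dimethylcyclodeca-1(10),4-diene (CNP0125882.1)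
Conditions: (S)-2-methyl-CBS-oxazaborolidine (20 mol %), catecholborane, toluene, −78 °C
Reagents that add atoms: none
Why: In this Corey–Bakshi–Shibata reduction the C4 alkenyl carbon acts as the large and the C2 methylene as the small substituent, so the (S)‑oxazaborolidine should deliver hydride 1,2 to give the 3R carbinol by reagent control without touching the esters.

**Compound list**

1 | (S)-(+)-carvone, (5S)-2-methyl-5-(prop-1-en-2-yl)cyclohex-2-en-1-one | CC1=CC[C@@H](CC1=O)C(C)=C | starting material
2 | (S)-carvotanacetone, (5S)-5-isopropyl-2-methylcyclohex-2-en-1-one | CC1=CC[C@@H](CC1=O)C(C)C | intermediate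
3 | (5S)-5-isopropyl-2-methylcyclohexa-1,3-dien-1-yl acetate | CC1=C(OC(C)=O)C[C@H](C=C1)C(C)C | intermediate
4 | 3,4-epoxide of 3, epoxide oxygen trans to isopropyl (not isolated) | CC(=O)OC1=C(C)[C@H]2O[C@H]2[C@H](C(C)C)C1 | intermediate
5 | (4S,5S)-4-hydroxy-5-isopropyl-2-methylcyclohex-2-en-1-one (6β-OH, trans to isopropyl) | O[C@@H]1C=C(C)C(=O)C[C@H]1C(C)C | intermediate
6 | (1R,6S)-6-isopropyl-3-methyl-4-oxocyclohex-2-en-1-yl 4-nitrobenzoate (ester oxygen cis to isopropyl) | O=C(O[C@H]1C=C(C)C(=O)C[C@H]1C(C)C)c1ccc(cc1)[N+](=O)[O-] | intermediate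
7 | (4R,5S)-4-hydroxy-5-isopropyl-2-methylcyclohex-2-en-1-one (6α-OH, cis to isopropyl) | O[C@H]1C=C(C)C(=O)C[C@H]1C(C)C | intermediate
8 | (4R,5S)-4-(tert-butyldimethylsilyloxy)-5-isopropyl-2-methylcyclohex-2-en-1-one | CC(C)(C)[Si](C)(C)O[C@H]1C=C(C)C(=O)C[C@H]1C(C)C | intermediate
9 | sodium α′-enolate of 8 (not isolated) | CC(C)(C)[Si](C)(C)O[C@H]1C=C(C)C([O-])=C[C@H]1C(C)C.[Na+] | intermediate
10 | 4-(TBSO)-6-hydroxy-5-isopropyl-2-methylcyclohex-2-en-1-one, 6α-OTBS, 7α-iPr, 8β-OH | CC(C)(C)[Si](C)(C)O[C@H]1C=C(C)C(=O)[C@H](O)[C@H]1C(C)C | intermediate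
11 | TOM ether of 10, 8β-OCH2OSi(iPr)3 | CC(C)(C)[Si](C)(C)O[C@H]1C=C(C)C(=O)[C@H](OCO[Si](C(C)C)(C(C)C)C(C)C)[C@H]1C(C)C | intermediate
12 | methallyl bromide (3-bromo-2-methylprop-1-ene) | C=C(C)CBr | starting material
13 | lithium enolate of 11 (not isolated) | CC(C)(C)[Si](C)(C)O[C@H]1C=C(C)C([O-])=C(OCO[Si](C(C)C)(C(C)C)C(C)C)[C@H]1C(C)C.[Li+] | intermediate
14 | 4-(TBSO)-5-isopropyl-2-methyl-6-(2-methylallyl)-6-[(triisopropylsilyloxy)methoxy]cyclohex-2-en-1-one, 6α-OTBS, 7α-iPr, 8α-OTOM, 8β-methallyl | CC(C)(C)[Si](C)(C)O[C@H]1C=C(C)C(=O)[C@](OCO[Si](C(C)C)(C(C)C)C(C)C)(CC(C)=C)[C@H]1C(C)C | intermediate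
15 | allylmagnesium bromide | C=CC[Mg]Br | starting material
16 | 1-allyl-4-(TBSO)-5-isopropyl-2-methyl-6-(2-methylallyl)-6-[(triisopropylsilyloxy)methoxy]cyclohex-2-en-1-ol, allyl and methallyl β, 3-OH, 6-OTBS, 7-iPr and 8-OTOM α | CC(C)(C)[Si](C)(C)O[C@H]1C=C(C)[C@](O)(CC=C)[C@](OCO[Si](C(C)C)(C(C)C)C(C)C)(CC(C)=C)[C@H]1C(C)C | intermediate
17 | cis-fused 2-(TBSO)-1-isopropyl-4,7-dimethyl-8a-[(triisopropylsilyloxy)methoxy]-1,2,4a,5,8,8a-hexahydronaphthalen-4a-ol, 1-iPr, 2-O, 4a-OH and 8a-O all α | CC(C)(C)[Si](C)(C)O[C@H]1C=C(C)[C@]2(O)CC=C(C)C[C@]2(OCO[Si](C(C)C)(C(C)C)C(C)C)[C@H]1C(C)C | intermediate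
18 | cis-fused 1-isopropyl-4,7-dimethyl-1,2,4a,5,8,8a-hexahydronaphthalene-2,4a,8a-triol, three hydroxyls and isopropyl all α (key-step precursor) | O[C@H]1C=C(C)[C@]2(O)CC=C(C)C[C@]2(O)[C@H]1C(C)C | intermediate
19 | cyclic diacetoxy tetravalent-lead diester of the 4a,8a-glycol of 18 (not isolated) | O[C@H]1C=C(C)[C@]2(O[Pb]3(OC(C)=O)OC(C)=O)CC=C(C)C[C@]2(O3)[C@H]1C(C)C | intermediate
20 | (1(10)Z,4Z,6S,7S)-6-hydroxy-7-isopropyl-4,10-dimethylcyclodeca-1(10),4-diene-3,8-dione (key-step product) | O[C@H]1/C=C(/C)C(=O)C/C=C(/C)CC(=O)[C@H]1C(C)C | intermediate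
21 | C6-O acetaldehyde hemiacetal of 20, held on samarium (not isolated) | CC(O)O[C@H]1/C=C(/C)C(=O)C/C=C(/C)CC(=O)[C@H]1C(C)C | intermediate
22 | (1(10)Z,4Z,6S,7R,8S)-6-acetoxy-8-hydroxy-7-isopropyl-4,10-dimethylcyclodeca-1(10),4-dien-3-one | CC(=O)O[C@H]1/C=C(/C)C(=O)C/C=C(/C)C[C@H](O)[C@H]1C(C)C | intermediate
23 | (1(10)Z,4Z,6S,7R,8S)-6-acetoxy-8-benzoyloxy-7-isopropyl-4,10-dimethylcyclodeca-1(10),4-dien-3-one | CC(=O)O[C@H]1/C=C(/C)C(=O)C/C=C(/C)C[C@H](OC(=O)c2ccccc2)[C@H]1C(C)C | intermediate
24 | (1(10)Z,4Z,3R,6S,7R,8S)-6-acetoxy-8-benzoyloxy-3-hydroxy-7-isopropyl-4,10-dimethylcyclodeca-1(10),4-diene, CNP0125882.1 | CC(=O)O[C@H]1/C=C(/C)[C@H](O)C/C=C(/C)C[C@H](OC(=O)c2ccccc2)[C@H]1C(C)C | target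

**Step count and risks**

Total step count: 16. Longest linear sequence: 16 steps from (S)-carvone (1).

Steps most likely to fail:

1. Step 14 (Evans–Tishchenko). The C6 hydroxyl may be withdrawn into hemiketal formation with the C3 ketone across the cis C4=C5 bond, or the β‑hydroxy ketone may open by retro‑aldol cleavage, before the hemiacetal can transfer hydride. The fallback sets out from 20 and returns at 23. Directed reduction with Me4NBH(OAc)3 in AcOH/MeCN at −30 °C (Saksena–Evans reduction) relies on boron bound to C6–O for internal hydride delivery and should give the anti diol (1(10)Z,4Z,6S,7R,8S)-6,8-dihydroxy-7-isopropyl-4,10-dimethylcyclodeca-1(10),4-dien-3-one F3. The C8 hydroxyl is then benzoylated (BzCl, pyridine, −20 °C) in preference to the allylic C6 hydroxyl, which is held near the C3 carbonyl, to give the 8-benzoate of the diol F4. Acetylation of C6–OH (Ac2O, Et3N, DMAP) then gives 23.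

2. Step 3 (γ‑hydroxylation). Regiocontrol may be lost if the peracid attacks the tetrasubstituted enol‑acetate bond C3=C4 instead of C5=C6. The fallback sets out from 2 and returns at 5. KOtBu in tBuOH/THF forms the extended dienolate, and kinetic α‑protonation (quench into aq. AcOH) gives the deconjugated ketone (5S)-5-isopropyl-2-methylcyclohex-3-en-1-one F1. mCPBA epoxidises its only alkene trans to isopropyl to give the β,γ-epoxy ketone F2, and catalytic DBU opens the epoxide by E1cB elimination to 5.

3. Step 16 (C3 reduction). Facial selectivity may be poor if the conformation of the ten‑membered ring overrides the catalyst. The fallback sets out from 23 and returns at 24. Luche reduction (NaBH4, CeCl3·7H2O, MeOH, −78 °C) leaves the choice of face to peripheral attack on the ring. If this gives the 3S alcohol, the 3-epimer of the target F5, Mitsunobu inversion with formic acid (PPh3, iPrO2CN=NCO2iPr) gives the 3R formate of the target F6. Its formyl group is removed by KHCO3 in MeOH in the presence of the acetate and benzoate, which gives 24.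

Further compounds
F1 | step 3 | (5S)-5-isopropyl-2-methylcyclohex-3-en-1-one (C2 epimers) | CC1C=C[C@@H](CC1=O)C(C)C
F2 | step 3 | 3,4-epoxide of F1, epoxide oxygen trans to isopropyl | O=C1C(C)[C@H]2O[C@H]2[C@H](C(C)C)C1
F3 | step 14 | (1(10)Z,4Z,6S,7R,8S)-6,8-dihydroxy-7-isopropyl-4,10-dimethylcyclodeca-1(10),4-dien-3-one | O[C@H]1/C=C(/C)C(=O)C/C=C(/C)C[C@H](O)[C@H]1C(C)C
F4 | step 14 | 8-benzoate of F3 | O[C@H]1/C=C(/C)C(=O)C/C=C(/C)C[C@H](OC(=O)c2ccccc2)[C@H]1C(C)C
F5 | step 16 | 3S epimer of the target | CC(=O)O[C@H]1/C=C(/C)[C@@H](O)C/C=C(/C)C[C@H](OC(=O)c2ccccc2)[C@H]1C(C)C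
F6 | step 16 | 3R formate of the target | CC(=O)O[C@H]1/C=C(/C)[C@H](OC=O)C/C=C(/C)C[C@H](OC(=O)c2ccccc2)[C@H]1C(C)C
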